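(The earlier runs and the new flask were generated by integration with made-up constants, and the scatter is random.)

| setting | delta | theta | zeta | flask |
|---|---|---|---|---|
| J | 0.10 M | 0.10 M | 0.15 M | 0.10 M |
| Q | 0.070 M (fed, over 80 s) | 0.16 M (fed, over 80 s) | 0.105 M (fed, over 80 s) | 0.105 M (fed, over 80 s) |
| E | 5.9 mM (held) | 5.9 mM (held) | 5.9 mM (held) | 5.9 mM (held) |
| remark | run made earlier; the fed solution adds 0.25 times the starting volume | run made earlier; the fed solution adds 0.25 times the starting volume | run made earlier; the fed solution adds 0.25 times the starting volume | the fed solution adds 0.25 times the starting volume |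
| time |  |  |  | 20 min |

| run | time / min | X / % | J / % |
|---|---|---|---|
| delta | 2.00 | 5.2 | 92.9 |
| delta | 6.00 | 14.1 | 85.2 |
| delta | 12.0 | 23.3 | 77.1 |
| delta | 15.0 | 27.0 | 73.4 |
| delta | 25.0 | 37.7 | 62.9 |
| theta | 2.00 | 9.2 | 90.8 |
| theta | 6.00 | 20.6 | 79.5 |
| theta | 12.0 | 30.8 | 67.9 |
| theta | 15.0 | 35.6 | 63.6 |
| theta | 25.0 | 48.0 | 53.1 |
| zeta | 5.00 | 12.4 | 86.8 |
| zeta | 10.0 | 18.8 | 80.6 |
| zeta | 15.0 | 25.1 | 76.0 |
| zeta | 20.0 | 28.3 | 70.8 |
| zeta | 25.0 | 31.6 | 68.5 |

(scatter of a reading: 0.5 percentage points)

- every charge counts on the volume at the start, and the solution that is fed holds the whole dose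
- at the start none of D is dissolved
- what may be going on: Z + D <-> L; E <-> D; J + G -> Z + X; G + Z <-> Q

- the largest share of what was charged as J, at 20 min belongs to (J / X)
- the largest share itself, whichever of these holds it, in percent of the J charged

The vessel has its Q within 80 s, sooner than the first reading, so I treat Q as charged at the start. I count in fractions of the J charged. In delta at 15.0 min, X and J add to 100%, so what is not X is J. But no run has the flask's Q per J: zeta has the flask's Q, but at a higher J, so I go to logarithms. Delta and theta differ in Q, 0.700 against 1.60 per J. At 25.0 min their X readings give a slope of 0.292. This is the Q exponent, the change of ln X per change of ln Q at fixed J and time, an apparent order. Delta's slope in time is 0.653, which puts delta at X 32.6% at 20 min. The flask's Q, 1.05 per J, raises that to 36.7%. So I expect J at 63.3%, more than X.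

The forecast says J, at 62.3%, within 60.5% to 64%, seeing Q as “a reservoir that releases G”. My J lies 1 percentage point higher.

The flask gives J at 63.2%, and X at 36.8%.

    Z + D ⇌ L, settled at all times (K = 5.30 × 10⁶ M⁻¹)
    E ⇌ D, rate k2*(csat - [D]) (kL = 0.00590 s⁻¹)
    J + G → Z + X (k = 0.140 M⁻¹ s⁻¹)
    G + Z ⇌ Q, settled at all times (K = 1300 M⁻¹)

In the flask at 10.1 min, J has a half-life of 35 min by the step from J + G to Z + X, longer than the 20 min of the run. G has 1.4 min by the same step, far shorter, while Q still holds 62.5% of its own charge at 20.0 min. From my delta value to the flask's X the slope is 0.297. Carried by the Q exponent to a neighbour flask with 2.60 equiv of Q, X becomes 47.9%; that neighbour stands at 50.1%.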